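The nitrogen ring is disconnected at C4–C3 and C1–N, so that it is annulated last onto a preformed 5-aryl ring A. The key step exploits that C4 is a benzylic carbon of ring A ortho to C8a, the carbon bearing C1: with C1 present as a nitrile, the C4 methyl of biaryl 13 is acidic. In one flask, lateral lithiation and addition to the sulfinimine of acetaldehyde (16) form C4–C3 and set C3, MeLi converts the nitrile into the C1 methyl ketimine, and acid removes the auxiliary so that the C3 amine closes C1–N. Alkylation at nitrogen and hydride reduction of dihydroisoquinoline 20 then set C1 cis to C3.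

Key step: step 8

Remark: atoms are numbered as in the isoquinoline (ring A is its benzene ring, primed numbers belong to the naphthalene); the SMILES fixes only C1 (R) and C3 (S), a cis pair, and not the hindered C5–C1′ axis, so both atropo-diastereomers are taken as the target and the axis is not controlled.

Step 1
Reactants: 1 1-(3-methoxyphenyl)propan-2-one
Product: 2 1-(2-bromo-5-methoxyphenyl)propan-2-one
Conditions: NBS, MeCN, 0 °C to rt, dark
Reagents that add atoms: N-bromosuccinimide, O=C1CCC(=O)N1Br
Why: Electrophilic aromatic bromination, in which NBS in MeCN should brominate the anisole ring para to the methoxy group (the position ortho to the side chain) faster than the enolisable ketone; the bromine blocks this position in step 3 and later serves as the coupling handle.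

Step 2
Reactants: 2 1-(2-bromo-5-methoxyphenyl)propan-2-one; 3 tert-butyl 2-(diethoxyphosphoryl)acetate
Product: 4 tert-butyl 4-(2-bromo-5-methoxyphenyl)-3-methylbut-2-enoate (E/Z mixture)
Conditions: NaH, THF, 0 °C to rt
Reagents that add atoms: none
Why: Horner–Wadsworth–Emmons olefination of the methyl ketone; the E/Z (and any deconjugated) isomers are carried on together because all of them should converge in step 3.

Step 3
Reactants: 4 tert-butyl 4-(2-bromo-5-methoxyphenyl)-3-methylbut-2-enoate
Product: 6 5-bromo-8-methoxy-3-methylnaphthalen-1-ol, via carboxylic acid 5 (not isolated)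
Conditions: P2O5 in MeSO3H (1:10 w/w), rt to 45 °C
Reagents that add atoms: none
Why: Intramolecular Friedel–Crafts acylation, in which the strong acid cleaves the tert-butyl ester to 5, equilibrates the alkene isomers through the O-protonated enoic acid and closes the activated acid onto the only free position ortho to the side chain (ortho to OMe, the para position being blocked by bromine), after which the dienone tautomerises to the naphthol.

Step 4
Reactants: 6 5-bromo-8-methoxy-3-methylnaphthalen-1-ol
Product: 7 1-bromo-4,5-dimethoxy-7-methylnaphthalene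
Conditions: MeI, K2CO3, DMF, 50 °C
Reagents that add atoms: iodomethane, CI
Why: Williamson O-methylation of the naphthol; DMF and warming are chosen because the OH is hydrogen-bonded to the peri methoxy oxygen.

Step 5
Reactants: 8 1-bromo-2,4-dimethoxy-6-methylbenzene
Product: 10 3-bromo-4,6-dimethoxy-2-methylbenzonitrile, via N-chlorosulfonyl amide 9 (not isolated)
Conditions: ClSO2NCO, CH2Cl2, 0 °C to rt; DMF, 0 °C to rt
Reagents that add atoms: chlorosulfonyl isocyanate, O=C=NS(=O)(=O)Cl
Why: Electrophilic aromatic substitution with chlorosulfonyl isocyanate followed by DMF-induced loss of the chlorosulfonyl group from 9 (direct cyanation); attack is expected at the free position next to the methyl group, para to one methoxy group and ortho to the other, because the position between the two methoxy groups is the more hindered one.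

Step 6
Reactants: 7 1-bromo-4,5-dimethoxy-7-methylnaphthalene; 10 3-bromo-4,6-dimethoxy-2-methylbenzonitrile
Product: 13 3-(4,5-dimethoxy-7-methylnaphthalen-1-yl)-4,6-dimethoxy-2-methylbenzonitrile (racemic at the axis), via naphthyllithium 11 (not isolated), via naphthylzinc chloride 12 (not isolated)
Conditions: n-BuLi, THF, −78 °C; ZnCl2, −78 °C to rt; 10, Pd2(dba)3 (cat.), 2-dicyclohexylphosphino-2′,6′-diisopropoxybiphenyl (cat.), THF/NMP, 70 °C
Reagents that add atoms: none
Why: Negishi cross-coupling, in which bromine–lithium exchange and transmetalation give arylzinc 12, which tolerates the nitrile and the acidic benzylic methyl of 10, and zerovalent palladium carrying the bulky electron-rich biarylphosphine should insert into the hindered C–Br bond and deliver the tri-ortho-substituted biaryl.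

Step 7
Reactants: 14 4-methylbenzenesulfinamide (the enantiomer needed for step 8); 15 acetaldehyde
Product: 16 (E)-N-ethylidene-4-methylbenzenesulfinamide
Conditions: Ti(OEt)4, CH2Cl2, rt
Reagents that add atoms: none
Why: Ti(OEt)4-mediated condensation of the primary sulfinamide with the aldehyde to the E-sulfinimine; sulfur is not touched, so its configuration is retained.

Step 8
Reactants: 13 3-(4,5-dimethoxy-7-methylnaphthalen-1-yl)-4,6-dimethoxy-2-methylbenzonitrile; 16 (E)-N-ethylidene-4-methylbenzenesulfinamide (whichever enantiomer leads to the 3S series)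
Product: 20 (3S)-5-(4,5-dimethoxy-7-methylnaphthalen-1-yl)-6,8-dimethoxy-1,3-dimethyl-3,4-dihydroisoquinoline, via lithium sulfinamide adduct 17 (not isolated), via dilithio ketimine 18 (not isolated), via amino ketimine 19 (not isolated)
Conditions: LiN(iPr)2, THF, −78 °C; 16, −78 °C; MeLi, −78 to 0 °C; HCl, MeOH, rt; aq. NaHCO3
Reagents that add atoms: methyllithium, [Li]C
Why: LiN(iPr)2 removes a proton from the C4 methyl of 13, the only position acidified by the ortho nitrile (lateral lithiation), and the benzylic anion adds to the C=N bond of 16 to form C4–C3 (17); MeLi then adds to the nitrile to give the C1 methyl ketimine (18), and HCl in MeOH cleaves the N–S bond so that the freed C3 amine of 19 condenses with the ketimine, with loss of ammonia, to form C1–N. The closest known reaction type is the addition of laterally lithiated o-tolunitriles to p-toluenesulfinimines, followed by organolithium addition to the nitrile and acid-induced cyclisation to 3,4-dihydroisoquinolines, here run in one flask. The nitrogen ring closes by 6-exo-trig attack of the amine on the protonated exocyclic C1=N bond, followed by elimination. C3 is controlled by the sulfinyl auxiliary: in a six-membered chair transition state lithium bound to the sulfinyl oxygen delivers the carbanion, the p-tolyl group sits equatorial, and the enantiomer of 16 that directs attack to the Re face of the (E)-imine should give 3S. The step needs addition to the C=N bond in preference to deprotonation of the acetaldimine methyl and to self-condensation of the anion with a second nitrile; the low basicity of the delocalised anion at −78 °C and the flanking of the nitrile by a methoxy group and the C4 carbon should secure this, and N-lithiation of the sulfinamide shields sulfur from MeLi.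

Step 9
Reactants: 20 (3S)-5-(4,5-dimethoxy-7-methylnaphthalen-1-yl)-6,8-dimethoxy-1,3-dimethyl-3,4-dihydroisoquinoline
Product: 22 (1R,3S)-5-(4,5-dimethoxy-7-methylnaphthalen-1-yl)-6,8-dimethoxy-1,2,3-trimethyl-1,2,3,4-tetrahydroisoquinoline, via iminium iodide 21 (not isolated)
Conditions: MeI, acetone, rt; evaporation; NaBH4, MeOH, −20 to 0 °C
Reagents that add atoms: iodomethane, CI
Why: N-Alkylation of the cyclic imine to iminium salt 21 and hydride reduction, in which the C3 methyl group takes the pseudoaxial position to avoid allylic strain with the N-methyl group and hydride adds to C1 on the opposite face (1,3-induction), which should place the C1 methyl cis to the C3 methyl and give 1R.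

Compound list
1 | 1-(3-methoxyphenyl)propan-2-one | COc1cccc(CC(C)=O)c1 | starting material
2 | 1-(2-bromo-5-methoxyphenyl)propan-2-one | COc1ccc(Br)c(CC(C)=O)c1 | intermediate
3 | tert-butyl 2-(diethoxyphosphoryl)acetate | CCOP(=O)(OCC)CC(=O)OC(C)(C)C | starting material
4 | tert-butyl 4-(2-bromo-5-methoxyphenyl)-3-methylbut-2-enoate (E/Z mixture) | COc1ccc(Br)c(CC(C)=CC(=O)OC(C)(C)C)c1 | intermediate
5 | 4-(2-bromo-5-methoxyphenyl)-3-methylbut-2-enoic acid | COc1ccc(Br)c(CC(C)=CC(=O)O)c1 | intermediate
6 | 5-bromo-8-methoxy-3-methylnaphthalen-1-ol | COc1ccc(Br)c2cc(C)cc(O)c12 | intermediate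
7 | 1-bromo-4,5-dimethoxy-7-methylnaphthalene | COc1ccc(Br)c2cc(C)cc(OC)c12 | intermediate
8 | 1-bromo-2,4-dimethoxy-6-methylbenzene (2-bromo-3,5-dimethoxytoluene) | Cc1cc(OC)cc(OC)c1Br | starting material
9 | 3-bromo-N-(chlorosulfonyl)-4,6-dimethoxy-2-methylbenzamide | Cc1c(Br)c(OC)cc(OC)c1C(=O)NS(=O)(=O)Cl | intermediate
10 | 3-bromo-4,6-dimethoxy-2-methylbenzonitrile | Cc1c(Br)c(OC)cc(OC)c1C#N | intermediate
11 | (4,5-dimethoxy-7-methylnaphthalen-1-yl)lithium | [Li]c1ccc(OC)c2c(OC)cc(C)cc12 | intermediate
12 | chloro(4,5-dimethoxy-7-methylnaphthalen-1-yl)zinc | Cl[Zn]c1ccc(OC)c2c(OC)cc(C)cc12 | intermediate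
13 | 3-(4,5-dimethoxy-7-methylnaphthalen-1-yl)-4,6-dimethoxy-2-methylbenzonitrile | Cc1c(-c2ccc(OC)c3c(OC)cc(C)cc23)c(OC)cc(OC)c1C#N | intermediate
14 | 4-methylbenzenesulfinamide (one enantiomer; sulfur drawn without its configuration here and in 16–18) | Cc1ccc(cc1)S(N)=O | starting material
15 | acetaldehyde | CC=O | starting material
16 | (E)-N-ethylidene-4-methylbenzenesulfinamide | C/C=N/S(=O)c1ccc(C)cc1 | intermediate
17 | lithium salt of N-[(2S)-1-[2-cyano-6-(4,5-dimethoxy-7-methylnaphthalen-1-yl)-3,5-dimethoxyphenyl]propan-2-yl]-4-methylbenzenesulfinamide | N#Cc1c(OC)cc(OC)c(-c2ccc(OC)c3c(OC)cc(C)cc23)c1C[C@H](C)N([Li])S(=O)c1ccc(C)cc1 | intermediate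
18 | N,N′-dilithio derivative of the methyl ketimine formed from 17 at the nitrile | CC(=N[Li])c1c(OC)cc(OC)c(-c2ccc(OC)c3c(OC)cc(C)cc23)c1C[C@H](C)N([Li])S(=O)c1ccc(C)cc1 | intermediate
19 | (2S)-1-[6-(4,5-dimethoxy-7-methylnaphthalen-1-yl)-2-(1-iminoethyl)-3,5-dimethoxyphenyl]propan-2-amine | CC(=N)c1c(OC)cc(OC)c(-c2ccc(OC)c3c(OC)cc(C)cc23)c1C[C@H](C)N | intermediate
20 | (3S)-5-(4,5-dimethoxy-7-methylnaphthalen-1-yl)-6,8-dimethoxy-1,3-dimethyl-3,4-dihydroisoquinoline | CC1=N[C@@H](C)Cc2c1c(OC)cc(OC)c2-c1ccc(OC)c2c(OC)cc(C)cc12 | intermediate
21 | (3S)-5-(4,5-dimethoxy-7-methylnaphthalen-1-yl)-6,8-dimethoxy-1,2,3-trimethyl-3,4-dihydroisoquinolin-2-ium iodide | CC1=[N+](C)[C@@H](C)Cc2c1c(OC)cc(OC)c2-c1ccc(OC)c2c(OC)cc(C)cc12.[I-] | intermediate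
22 | (1R,3S)-5-(4,5-dimethoxy-7-methylnaphthalen-1-yl)-6,8-dimethoxy-1,2,3-trimethyl-1,2,3,4-tetrahydroisoquinoline | COc1cc(OC)c2c(c1-c1ccc(OC)c3c(OC)cc(C)cc13)C[C@H](C)N(C)[C@@H]2C | target

Total step count: 9. Longest linear sequence: 7 steps (steps 1, 2, 3, 4, 6, 8, 9).

Steps most likely to fail

Step 8. The carbanion may deprotonate the acetaldimine instead of adding to it. Facial selectivity toward the small methyl-substituted imine may erode, and this cannot be repaired later because the auxiliary is lost in the same flask. Metalation next to the nitrile may also outrun the addition of MeLi. The fallback sets C3 by reduction instead of addition; it sets out from 13 and comes back at 20. Lateral lithiation of 13 (LiN(iPr)2, THF, −78 °C) and acylation with N-methoxy-N-methylacetamide should give aryl acetone F1. Condensation with (S)-2-methylpropane-2-sulfinamide (Ti(OEt)4, THF, 60 °C) should give N-sulfinyl ketimine F2. NaBH4 (THF, −50 °C) should deliver hydride through the chelated transition state to give (S,S)-sulfinamide F3, whose diastereomers can be separated by chromatography while the auxiliary is still attached. MeLi (THF, −78 to 0 °C) and then HCl in MeOH, as in the last two stages of step 8, should close the ring to 20.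

Step 6. Oxidative addition into the doubly ortho-substituted, electron-rich bromide and transmetalation to the hindered centre may be slow, so that protonation and homocoupling of the organozinc take over. The fallback replaces the zinc reagent made in the flask by an isolable boron nucleophile; it sets out from 7 and comes back at 13. Bromine–lithium exchange on 7 (n-BuLi, THF, −78 °C), quenching with B(OiPr)3 and acidic work-up should give boronic acid F4, which can be purified. Suzuki–Miyaura coupling with 10 (Pd(OAc)2, 2-dicyclohexylphosphino-2′,6′-dimethoxybiphenyl, K3PO4, toluene/H2O, 100 °C) should then give 13.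

Step 3. E/Z equilibration may be incomplete (only the Z acid can close), and the strong acid may cause loss or migration of the bromine para to the methoxy group. The fallback closes the ring through a ketene under buffered conditions; it sets out from 4 and comes back at 6. Cleavage of the tert-butyl ester with CF3CO2H (CH2Cl2, rt) should give acid 5, now isolated. Heating with Ac2O and NaOAc (140 °C) should form the mixed anhydride and the vinylketene, whose 6π-electrocyclisation and O-acetylation give naphthyl acetate F5. Methanolysis (K2CO3, MeOH, rt) should then give 6.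

Further compounds
F1 | step 8 | 3-(4,5-dimethoxy-7-methylnaphthalen-1-yl)-4,6-dimethoxy-2-(2-oxopropyl)benzonitrile | CC(=O)Cc1c(-c2ccc(OC)c3c(OC)cc(C)cc23)c(OC)cc(OC)c1C#N
F2 | step 8 | (S,E)-N-[1-[2-cyano-6-(4,5-dimethoxy-7-methylnaphthalen-1-yl)-3,5-dimethoxyphenyl]propan-2-ylidene]-2-methylpropane-2-sulfinamide | C/C(Cc1c(-c2ccc(OC)c3c(OC)cc(C)cc23)c(OC)cc(OC)c1C#N)=N\[S@@](=O)C(C)(C)C
F3 | step 8 | (S)-N-[(2S)-1-[2-cyano-6-(4,5-dimethoxy-7-methylnaphthalen-1-yl)-3,5-dimethoxyphenyl]propan-2-yl]-2-methylpropane-2-sulfinamide | N#Cc1c(OC)cc(OC)c(-c2ccc(OC)c3c(OC)cc(C)cc23)c1C[C@H](C)N[S@@](=O)C(C)(C)C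
F4 | step 6 | (4,5-dimethoxy-7-methylnaphthalen-1-yl)boronic acid | OB(O)c1ccc(OC)c2c(OC)cc(C)cc12
F5 | step 3 | 5-bromo-8-methoxy-3-methylnaphthalen-1-yl acetate | COc1ccc(Br)c2cc(C)cc(OC(C)=O)c12
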